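**Plan**

Numbering: ring C5 (isopropenyl CH; isopropenyl centre C4), C6 (lactone O–CH), C7 (fusion CH), C8 (ester O–CH), C9 (CH2), C10 (Me, vinyl C1=C2); C11 acetoxy carbon, C12 lactone C=O; α = ring face of the C10 vinyl group.
Cuts, in order: the O11 acetate and the O8 ester; the lactone at C7–C11 and O6–C12 (to an O6 pyruvate and a C7=C8 enol silane); the C1 and C4 olefins (to an acetal carbon and a lactone carbonyl); last C9–C10 and C5–C6.
Enabling feature: the vinyl on C10 and the isopropenyl on C5 are cis and share the α face with O6, and C6 and C8 are oxygenated across an unsubstituted C9H2. This is the imprint of an endo [4+2] of a 1,3-dioxygenated butadiene (C6–C7–C8–C9) on a β-methylbutenolide (C4–C5–C10–C1).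
Forward: the cyclohexene (the only carbocycle) and a temporary acetal-lactone form together in the cycloaddition; that lactone is unzipped to vinyl and isopropenyl; the γ-lactone is then closed from O6 onto C7 by a pyruvate tether; reduction, Mitsunobu esterification and acetylation finish.
Stereochemistry: (−)-menthol, through the butenolide acetal carbon, fixes C10, C5 and C6 in the cycloaddition; C7 and C11 follow from the cis tether; C8 from β-face hydride delivery and SN2 inversion.

Key step: step 4

Assumption: acid equilibration with crystallisation is taken to deliver the (5R) menthyl acetal, as for the unmethylated parent butenolide; if the (5S) epimer crystallised instead, (+)-menthol would be used and every later argument would hold unchanged.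

**Route**

Step 1
Reactants: 1 5-hydroxy-4-methylfuran-2(5H)-one; 2 (−)-menthol
Product: 3 (5R)-5-[(1R,2S,5R)-menthyloxy]-4-methylfuran-2(5H)-one
Conditions: camphorsulfonic acid (cat.), toluene, reflux with azeotropic removal of water; crystallisation from hexane, acid-equilibrated mother liquor recycled
Reagents that add atoms: none
Why: Acid-catalysed acetalisation of the cyclic pseudo-acid; the acetal carbon epimerises under the same acid, so crystallisation should collect the mixture as the single (5R) epimer (crystallisation-induced diastereomer transformation).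

Step 2
Reactants: 4 (E)-4-methoxybut-3-en-2-one; 5 benzyl alcohol
Product: 6 (E)-4-(benzyloxy)but-3-en-2-one
Conditions: PPTS (cat.), toluene, 80 °C, reduced pressure to remove MeOH
Reagents that add atoms: none
Why: Acid-catalysed addition–elimination (transetherification of a vinylogous ester) driven by removal of methanol, the E enone being the thermodynamic isomer; benzyl is chosen because it can later be removed reductively, which spares the enol silane.

Step 3
Reactants: 6 (E)-4-(benzyloxy)but-3-en-2-one
Product: 7 (E)-1-(benzyloxy)-3-(tert-butyldimethylsilyloxy)buta-1,3-diene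
Conditions: TBSOTf, Et3N, Et2O, 0 °C
Reagents that add atoms: tert-butyldimethylsilyl trifluoromethanesulfonate, CC(C)(C)[Si](C)(C)OS(=O)(=O)C(F)(F)F
Why: Soft enolisation of the methyl ketone and O-silylation (silyl enol ether formation) gives the 2-silyloxydiene without touching the E enol ether.

Step 4
Reactants: 3 (5R)-5-menthyloxy-4-methylfuran-2(5H)-one; 7 (E)-1-(benzyloxy)-3-(tert-butyldimethylsilyloxy)buta-1,3-diene
Product: 8 cycloadduct: 7-(benzyloxy)-5-(tert-butyldimethylsilyloxy)-3-(menthyloxy)-3a-methyl-3a,4,7,7a-tetrahydroisobenzofuran-1(3H)-one, cis-fused, benzyloxy (C6) cis to the lactone carbonyl (C4), menthyloxy on the lactone face away from the cyclohexene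
Conditions: toluene (concentrated), 2,6-di-tert-butyl-4-methylphenol (cat.), 1.2 GPa, 45 °C, 72 h
Reagents that add atoms: none
Why: A thermal, normal-electron-demand Diels–Alder reaction of a 1-alkoxy-3-silyloxybutadiene with a 5-alkoxybut-2-enolide, the closest known reaction class, run at high pressure because the β-methyl group makes the dienophile sluggish and the cycloaddition has a strongly negative activation volume. Bonding should be unsymmetrical, the electron-rich CH2 terminus C9 leading into the β-carbon C10 while the C6–C5 bond follows within one suprafacial transition state, so the cyclohexene ring (C5–C6–C7–C8–C9–C10) is closed by intermolecular [4+2] annulation across C5=C10 and is necessarily cis-fused to the lactone. The stereocentres C10 and C5 are set together by attack of the diene on the butenolide face opposite the menthyloxy group on the acetal carbon C1, and C6 is set relative to C5 by the endo arrangement of the diene under the lactone carbonyl, which puts the benzyloxy group cis to C4. The step needs head-to-tail regiochemistry (C9 to C10), endo topology and a single dienophile face; these are secured by the match between the largest diene HOMO coefficient at C9 and the largest LUMO coefficient at C10, by secondary overlap with the lactone carbonyl that pressure favours further, and by the bulky menthyloxy substituent that shields its own face. The C7=C8 enol silane that remains stores the C8 oxygen and keeps C7 as the carbon nucleophile for step 11.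

Step 5
Reactants: 8 cycloadduct
Product: 10 aldehyde amide (10α-formyl, 5α-N-methoxy-N-methylcarboxamide, 6α-benzyloxy, C7=C8 silyl enol ether), via ring-opened menthyl hemiacetal 9 (not isolated)
Conditions: Me(MeO)NH·HCl, iPrMgCl (2 equiv per amine salt), THF, −20 → 0 °C; aq. NH4Cl
Reagents that add atoms: N,O-dimethylhydroxylamine hydrochloride, CNOC.Cl
Why: Aminolysis of the acylal-type lactone by the magnesium amide (Weinreb amide formation) opens the ring at C4, and the hemiacetal 9 so released sheds menthol to give the neopentyl aldehyde at C1; no stereocentre is involved and the auxiliary is recovered.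

Step 6
Reactants: 10 aldehyde amide
Product: 11 vinyl amide (10α-vinyl, 5α-N-methoxy-N-methylcarboxamide)
Conditions: Ph3PCH3Br, NaHMDS, THF, 0 °C → rt
Reagents that add atoms: methyltriphenylphosphonium bromide, C[P+](c1ccccc1)(c1ccccc1)c1ccccc1.[Br-]
Why: Wittig methylenation of the non-enolisable aldehyde gives the C10 vinyl group, the N-methoxy-N-methylamide and the silyl enol ether being inert to the ylide.

Step 7
Reactants: 11 vinyl amide
Product: 12 methyl ketone (5α-acetyl, 10α-vinyl, 6α-benzyloxy, C7=C8 silyl enol ether)
Conditions: MeMgBr, THF, 0 °C → rt; aq. NH4Cl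
Reagents that add atoms: methylmagnesium bromide, C[Mg]Br
Why: Weinreb ketone synthesis: the magnesium-chelated tetrahedral adduct stops at single addition and releases the ketone only on work-up, so C5 (α to the new ketone, β to the benzyloxy group) never meets base as a ketone.

Step 8
Reactants: 12 methyl ketone
Product: 13 benzyl ether triene (5α-isopropenyl, 10α-vinyl, 6α-benzyloxy, C7=C8 silyl enol ether)
Conditions: Cp2TiMe2, toluene, 70 °C, dark
Reagents that add atoms: dimethyltitanocene (Cp2TiMe2), C[Ti](C)(C1C=CC=C1)C1C=CC=C1
Why: Petasis methylenation through Cp2Ti=CH2 is non-basic and tolerant of enol silanes, so the hindered, enolisable methyl ketone should give the isopropenyl group without epimerisation at C5 or β-elimination of benzyl alcohol.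

Step 9
Reactants: 13 benzyl ether triene
Product: 14 allylic alcohol (6α-hydroxy, C7=C8 silyl enol ether)
Conditions: lithium 4,4'-di-tert-butylbiphenylide (LiDBB), THF, −78 °C; MeOH at −78 °C
Reagents that add atoms: none
Why: Single-electron reductive cleavage of the benzylic C–O bond by the arene radical anion (dissolving-metal-type debenzylation) leaves isolated alkenes and the silyl enol ether intact, and the cold protic quench prevents silyl migration or anionic oxy-Cope rearrangement of the lithium alkoxide.

Step 10
Reactants: 14 allylic alcohol; 15 pyruvic acid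
Product: 16 pyruvate ester (6α-pyruvoyloxy, C7=C8 silyl enol ether)
Conditions: DCC, DMAP (cat.), pyridine, CH2Cl2, −20 → 0 °C
Reagents that add atoms: none
Why: Steglich esterification (carbodiimide activation, DMAP acyl transfer) of the secondary allylic alcohol under buffered conditions that leave the acid-sensitive enol silane untouched.

Step 11
Reactants: 16 pyruvate ester
Product: 17 hydroxy lactone ketone (cis-fused γ-lactone O6–C12(=O)–C11–C7 on the α face, 11-hydroxy-11-methyl with OH syn to C8, 8-oxo)
Conditions: SnCl4, 2,6-di-tert-butyl-4-methylpyridine, CH2Cl2, −78 °C; aq. NaHCO3; crude product taken on at once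
Reagents that add atoms: none
Why: Intramolecular Mukaiyama aldol addition: SnCl4 chelated by the 1,2-dicarbonyl unit activates the keto group, the C7=C8 enol silane attacks it in a 5-(enolexo)-exo-trig closure that the O6 tether can only deliver to the α face of C7 (cis ring fusion), and the compact transition state with the keto oxygen held over the enol carbon C8 and the methyl group on the convex face should set C11 with its hydroxyl syn to C8.

Step 12
Reactants: 17 hydroxy lactone ketone
Product: 18 diol (8α-hydroxy, 11-hydroxy)
Conditions: LiBH(s-Bu)3, THF, −78 °C; H2O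
Reagents that add atoms: none
Why: Hydride reduction with a bulky trialkylborohydride should come from the β face (equatorial trajectory), because the α face of C8 is flanked by the axial lactone oxygen O6 and the axial C10 vinyl group, giving the axial 8α alcohol; the lactone is inert at −78 °C.

Step 13
Reactants: 18 diol; 19 3-methylbut-3-enoic acid
Product: 20 hydroxy ester (8β-(3-methylbut-3-enoyloxy), 11-hydroxy)
Conditions: PPh3, DIAD, toluene, 0 °C → rt
Reagents that add atoms: none
Why: Mitsunobu esterification: the secondary 8α hydroxyl is activated as its alkoxyphosphonium salt and displaced by the carboxylate with inversion (SN2) to the 8β ester, the tertiary C11 hydroxyl cannot be activated, and the near-neutral medium keeps the β,γ-double bond of the acid out of conjugation.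

Step 14
Reactants: 20 hydroxy ester
Product: 21 CNP0106639.1
Conditions: Ac2O, DMAP, Et3N, CH2Cl2, rt
Reagents that add atoms: acetic anhydride, CC(=O)OC(C)=O
Why: DMAP-catalysed acetylation (nucleophilic catalysis) of the remaining tertiary α-hydroxy lactone; the amine base is too weak to isomerise the β,γ-unsaturated ester.

**Compound list**

1 | 5-hydroxy-4-methylfuran-2(5H)-one | CC1=CC(=O)OC1O | starting material
2 | (−)-menthol, (1R,2S,5R) | CC(C)[C@@H]1CC[C@@H](C)C[C@H]1O | starting material
3 | (5R)-5-[(1R,2S,5R)-menthyloxy]-4-methylfuran-2(5H)-one | O=C1O[C@@H](O[C@@H]2C[C@H](C)CC[C@H]2C(C)C)C(C)=C1 | intermediate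
4 | (E)-4-methoxybut-3-en-2-one | CO/C=C/C(C)=O | starting material
5 | benzyl alcohol | OCc1ccccc1 | starting material
6 | (E)-4-(benzyloxy)but-3-en-2-one | CC(=O)/C=C/OCc1ccccc1 | intermediate
7 | (E)-1-(benzyloxy)-3-(tert-butyldimethylsilyloxy)buta-1,3-diene | C=C(O[Si](C)(C)C(C)(C)C)/C=C/OCc1ccccc1 | intermediate
8 | cycloadduct: cis-fused cyclohexene γ-lactone menthyl acetal, 6α-benzyloxy, C7=C8 TBS enol ether, 10β-methyl | O=C1O[C@@H](O[C@@H]3C[C@H](C)CC[C@H]3C(C)C)[C@]2(C)CC(O[Si](C)(C)C(C)(C)C)=C[C@H](OCc4ccccc4)[C@H]12 | intermediate
9 | ring-opened menthyl hemiacetal (C4 N-methoxy-N-methylamide, C1 CH(OH)(O-menthyl)); not isolated | O[C@@H](O[C@@H]2C[C@H](C)CC[C@H]2C(C)C)[C@]1(C)CC(O[Si](C)(C)C(C)(C)C)=C[C@H](OCc3ccccc3)[C@@H]1C(=O)N(C)OC | intermediate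
10 | aldehyde amide: 10α-formyl, 10β-methyl, 5α-N-methoxy-N-methylcarboxamide, 6α-benzyloxy, C7=C8 TBS enol ether | O=C[C@]1(C)CC(O[Si](C)(C)C(C)(C)C)=C[C@H](OCc2ccccc2)[C@@H]1C(=O)N(C)OC | intermediate
11 | vinyl amide: 10α-vinyl, 5α-N-methoxy-N-methylcarboxamide, 6α-benzyloxy, C7=C8 TBS enol ether | C=C[C@]1(C)CC(O[Si](C)(C)C(C)(C)C)=C[C@H](OCc2ccccc2)[C@@H]1C(=O)N(C)OC | intermediate
12 | methyl ketone: 5α-acetyl, 10α-vinyl, 6α-benzyloxy, C7=C8 TBS enol ether | C=C[C@]1(C)CC(O[Si](C)(C)C(C)(C)C)=C[C@H](OCc2ccccc2)[C@@H]1C(C)=O | intermediate
13 | benzyl ether triene: 5α-isopropenyl, 10α-vinyl, 6α-benzyloxy, C7=C8 TBS enol ether | C=C[C@]1(C)CC(O[Si](C)(C)C(C)(C)C)=C[C@H](OCc2ccccc2)[C@@H]1C(C)=C | intermediate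
14 | allylic alcohol: 6α-hydroxy, 5α-isopropenyl, 10α-vinyl, C7=C8 TBS enol ether | C=C[C@]1(C)CC(O[Si](C)(C)C(C)(C)C)=C[C@H](O)[C@@H]1C(C)=C | intermediate
15 | pyruvic acid | CC(=O)C(=O)O | starting material
16 | pyruvate ester: 6α-pyruvoyloxy, C7=C8 TBS enol ether | C=C[C@]1(C)CC(O[Si](C)(C)C(C)(C)C)=C[C@H](OC(=O)C(C)=O)[C@@H]1C(C)=C | intermediate
17 | hydroxy lactone ketone: 8-oxo, cis-fused 12,6-lactone, 11-hydroxy-11-methyl (OH syn to C8) | C=C[C@]1(C)CC(=O)[C@H]2[C@H](OC(=O)[C@@]2(C)O)[C@@H]1C(=C)C | intermediate
18 | diol: 8α-hydroxy, 11-hydroxy, cis-fused 12,6-lactone | C=C[C@]1(C)C[C@H](O)[C@H]2[C@H](OC(=O)[C@@]2(C)O)[C@@H]1C(=C)C | intermediate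
19 | 3-methylbut-3-enoic acid | C=C(C)CC(=O)O | starting material
20 | hydroxy ester: 8β-(3-methylbut-3-enoyloxy), 11-hydroxy | C=C[C@]1(C)C[C@@H](OC(=O)CC(=C)C)[C@H]2[C@H](OC(=O)[C@@]2(C)O)[C@@H]1C(=C)C | intermediate
21 | CNP0106639.1: (5R,6R,7S,8R,10S,11S)-11-acetoxy-8-(3-methylbut-3-enoyloxy)elema-1,3-dien-12,6-olide (numbering as in the plan) | C=C[C@]1(C)C[C@@H](OC(=O)CC(=C)C)[C@H]2[C@H](OC(=O)[C@@]2(C)OC(C)=O)[C@@H]1C(=C)C | target

**Step count**

Total steps: 14. Longest linear sequence: 13 steps (steps 2–14, from (E)-4-methoxybut-3-en-2-one).

**Steps most likely to fail**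

Step 4. The β,β-disubstituted butenolide may react so slowly that desilylation or polymerisation of the diene outruns the cycloaddition, or endo selectivity may erode. The fallback sets out from 3. Addition of Br2 (CH2Cl2, 0 °C) should give the 3,4-dibromolactone F1, and elimination of HBr with Et3N the 3-bromobutenolide F2. Its lower LUMO should allow cycloaddition with 7 at lower pressure or on simple heating, to give the bromo cycloadduct F3 with the same regiochemistry, endo sense and face. Radical debromination (Bu3SnH, AIBN, toluene, 80 °C), in which the C5 radical takes hydrogen on the convex face and so keeps the cis fusion, comes back to the route at 8.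

Step 11. The Lewis acid may ionise the allylic C6–O bond, which is activated by the enol ether, so that the pyruvate is lost and a dienone forms before the ring closes; addition to the wrong face of the keto group is the second danger. The fallback sets out from 16. NBS (THF, −78 °C) should convert the enol silane regiospecifically into the 7β-bromo ketone F4. Ph3SnH with Et3B (toluene, −78 °C) then generates the C7 boron enolate under neutral radical conditions (Reformatsky-type reductive aldol). This enolate should add to the tethered keto group through a closed six-membered transition state with boron bridging O8 and O11, which places the C11 oxygen syn to C8 without any Lewis acid, and it comes back to the route at 17.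

Step 13. The activated hydroxyl is axial, hindered and flanked by anti-periplanar hydrogens on C7 and C9, so elimination to a cyclohexene, or simple return of the alcohol, may outrun substitution by the weakly acidic β,γ-unsaturated acid. The fallback sets out from 18. Mitsunobu inversion with the more acidic 4-nitrobenzoic acid should give the 8β 4-nitrobenzoate F5, and mild methanolysis (K2CO3, MeOH, 0 °C) the 8β alcohol F6. Steglich acylation with 19 (DCC, cat. DMAP, 0 °C), which now proceeds with retention, comes back to the route at 20.

**Further compounds**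

F1 | step 4 | (5R)-3,4-dibromo-5-menthyloxy-4-methyldihydrofuran-2(3H)-one (mixture at C3 and C4) | O=C1O[C@@H](O[C@@H]2C[C@H](C)CC[C@H]2C(C)C)C(C)(Br)C1Br
F2 | step 4 | (5R)-3-bromo-5-menthyloxy-4-methylfuran-2(5H)-one | O=C1O[C@@H](O[C@@H]2C[C@H](C)CC[C@H]2C(C)C)C(C)=C1Br
F3 | step 4 | bromo cycloadduct (8 with bromine on C5 in place of hydrogen) | O=C1O[C@@H](O[C@@H]3C[C@H](C)CC[C@H]3C(C)C)[C@]2(C)CC(O[Si](C)(C)C(C)(C)C)=C[C@H](OCc4ccccc4)[C@]12Br
F4 | step 11 | 7β-bromo ketone (8-oxo, 6α-pyruvoyloxy) | C=C[C@]1(C)CC(=O)[C@@H](Br)[C@H](OC(=O)C(C)=O)[C@@H]1C(C)=C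
F5 | step 13 | 8β 4-nitrobenzoate of the hydroxy lactone | C=C[C@]1(C)C[C@@H](OC(=O)c3ccc(cc3)[N+](=O)[O-])[C@H]2[C@H](OC(=O)[C@@]2(C)O)[C@@H]1C(=C)C
F6 | step 13 | 8β alcohol (C8 epimer of 18) | C=C[C@]1(C)C[C@@H](O)[C@H]2[C@H](OC(=O)[C@@]2(C)O)[C@@H]1C(=C)C
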